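## Retrosynthetic overview

1. Flavanone numbering is used, and doubly primed locants belong to the 7-methoxy half. On each ring A the ether oxygen O1 (O1'') sits on C8a (C8a''), next to C4a (C4a''), which carries the ketone carbon C4 (C4''). O1 and C4 are therefore one carboxyl group laid across two adjacent ring-A carbons, and the chain C2–C3(C4)–C3''(C4'')–C2'' is a 2,3-bis(arylidene)succinic acid.
2. The first disconnection removes the 7''-O-methyl group, giving the twofold-symmetric 5,7,5'',7''-tetraol with two homotopic 7-hydroxyls. The four phenols are then masked as benzyl ethers.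
3. Rings C are the only rings made, and they are closed last, one after the other. O1–C2 and O1''–C2'' come from catalyst-controlled oxa-Michael addition in an open bis(2'-hydroxychalcone), and C3 and C3'' settle as the 2,3-trans centres.
4. Rings A are attached with four bonds at once. O1–C8a, C4–C4a, O1''–C8a'' and C4''–C4a'' form by insertion of two 3,5-bis(benzyloxy)benzynes into the two carboxyl C–O bonds of (E,E)-bis(4-methoxybenzylidene)succinic acid.
5. Rings B and the succinyl chain come from 4-methoxybenzaldehyde and dimethyl succinate by two Stobbe condensations. The aryne precursor comes from phloroglucinol.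

Key step: step 8

Assumption: the thiourea pseudo-enantiomer that furnishes the 2S sense of closure is the one used; the sense is checked by circular dichroism after debenzylation.

## Route

Step 1
Reactants: 1 dimethyl succinate, 2 4-methoxybenzaldehyde
Product: 3 (E)-3-(methoxycarbonyl)-4-(4-methoxyphenyl)but-3-enoic acid
Conditions: NaOMe, MeOH, reflux; then aq. HCl
Reagents that add atoms: none
Why: Stobbe condensation, in which the succinate enolate adds to the aldehyde, the alkoxide lactonises onto the second ester, and E1cB opening of the lactone gives the half-ester with the aryl group trans to the ester carbonyl (E) to avoid allylic strain.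

Step 2
Reactants: 3 (E)-3-(methoxycarbonyl)-4-(4-methoxyphenyl)but-3-enoic acid
Product: 4 dimethyl (E)-2-(4-methoxybenzylidene)succinate
Conditions: MeOH, cat. H2SO4, reflux
Reagents that add atoms: methanol, CO
Why: Fischer esterification restores the second ester that the next Stobbe condensation needs for its lactone stage, and the trisubstituted alkene and the aryl ether are inert to catalytic acid in methanol.

Step 3
Reactants: 4 dimethyl (E)-2-(4-methoxybenzylidene)succinate, 2 4-methoxybenzaldehyde
Product: 6 (2E,3E)-2,3-bis(4-methoxybenzylidene)succinic acid, via bis-benzylidene half-ester 5 (not isolated)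
Conditions: NaOMe, MeOH, reflux; then aq. NaOH, reflux; then aq. HCl; light excluded
Reagents that add atoms: sodium hydroxide, [Na+].[OH-]
Why: A second Stobbe condensation at the remaining CH2 group, E-selective for the same steric reason, is followed in the same flask by saponification of the hindered conjugated ester, and the E,E-diacid should crystallise on acidification.

Step 4
Reactants: 7 phloroglucinol
Product: 8 3,5-bis(benzyloxy)phenol
Conditions: BnBr (2.0 equiv), K2CO3, DMF, 0 °C to rt
Reagents that add atoms: benzyl bromide, BrCc1ccccc1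
Why: Williamson etherification with two equivalents of halide gives a statistical mixture of mono-, di- and tri-ethers from this very cheap phenol, which is separated by chromatography.

Step 5
Reactants: 8 3,5-bis(benzyloxy)phenol
Product: 9 3,5-bis(benzyloxy)-2-bromophenol
Conditions: NBS (1.0 equiv), CH2Cl2, −78 °C to 0 °C
Reagents that add atoms: N-bromosuccinimide, O=C1CCC(=O)N1Br
Why: In this electrophilic aromatic bromination the two equivalent positions ortho to the free hydroxyl (each para to a benzyloxy group) are favoured over C4, which is shielded by two benzyloxy groups, and one equivalent of NBS at low temperature avoids dibromination.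

Step 6
Reactants: 9 3,5-bis(benzyloxy)-2-bromophenol
Product: 10 [3,5-bis(benzyloxy)-2-bromophenoxy]trimethylsilane
Conditions: HMDS, THF, 65 °C; evaporate
Reagents that add atoms: hexamethyldisilazane, C[Si](C)(C)N[Si](C)(C)C
Why: Neutral O-silylation of the phenol with HMDS forms only ammonia beside the product, so the crude silyl ether can be used after evaporation.

Step 7
Reactants: 10 [3,5-bis(benzyloxy)-2-bromophenoxy]trimethylsilane
Product: 12 3,5-bis(benzyloxy)-2-(trimethylsilyl)phenyl trifluoromethanesulfonate, via lithium silylphenolate 11 (not isolated)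
Conditions: n-BuLi (1.1 equiv), THF, −78 °C; then Tf2O (1.2 equiv), −78 °C to 0 °C
Reagents that add atoms: trifluoromethanesulfonic anhydride, O=S(=O)(OS(=O)(=O)C(F)(F)F)C(F)(F)F
Why: Bromine–lithium exchange at low temperature is faster than deprotonation of the benzylic OCH2 groups, the aryllithium takes the silyl group from the neighbouring oxygen (retro-Brook 1,3-O-to-C shift), and the lithium phenolate is trapped as the triflate.

Step 8
Reactants: 6 (2E,3E)-2,3-bis(4-methoxybenzylidene)succinic acid, 12 3,5-bis(benzyloxy)-2-(trimethylsilyl)phenyl trifluoromethanesulfonate (two equivalents react)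
Product: 16 (2E,3E)-1,4-bis[2,4-bis(benzyloxy)-6-hydroxyphenyl]-2,3-bis(4-methoxybenzylidene)butane-1,4-dione (open bis-chalcone), via 3,5-bis(benzyloxy)benzyne 13 (not isolated), via mono-insertion keto acid 14 (not isolated), via dipotassium bis-phenolate 15 (not isolated)
Conditions: CsF (8 equiv), THF (0.01 M), sealed vessel, 110 °C, dark, 12 added in three portions (2.4 equiv in all); then KOH, THF–EtOH–H2O, 0 °C to rt; then cold 1 M HCl
Reagents that add atoms: none
Why: Fluoride removes the silyl group of 12 and triflate leaves, releasing benzyne 13 slowly into a dilute solution of the carboxylate groups of 6 (deprotonated by excess CsF); each carboxylate oxygen adds to the aryne carbon remote from the flanking benzyloxy group (future C8a), the resulting aryl anion at C4a, held between two inductively stabilising oxygens, attacks its own ester carbonyl 4-exo-trig, and the strained benzoxetene alkoxide collapses to the ortho-acyl phenolate, first giving 14 and then the bis-ketone. The closest known reaction type is the CsF-induced insertion of arynes into the C–O bond of benzoic, aliphatic and acrylic acids, which needs hot, dilute THF so that the unimolecular acyl shift outruns bimolecular protonation to the aryl ester; here it runs twice on one molecule. No ring is closed for good (the four-membered ring is transient), no stereocentre is made, and both E double bonds are untouched. The step needs regioselectivity, and the 3-benzyloxy group secures it, because its inductive pull and the distortion it imposes on the aryne send the nucleophile to the distal carbon, so the ring oxygens end at C5 and C7. Hot fluoride is expected to push part of the material on to racemic flavanone rings, so the crude product is stirred with KOH, which reopens every closed ring by E1cB to the stabilised bis-phenolate 15 and saponifies aryl esters from premature protonation back to 6 or 14 for re-use. Cold acid then delivers the hydrogen-bonded open bis-chalcone 16, so ring closure is left to the chiral catalyst.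

Step 9
Reactants: 16 open bis-chalcone
Product: 18 (2S,3R,2''S,3''R)-5,7,5'',7''-tetrakis(benzyloxy)-4',4'''-dimethoxy-3,3''-biflavanone, via half-closed flavanone-chalcone 17 (not isolated)
Conditions: 1-[3,5-bis(trifluoromethyl)phenyl]-3-(9-deoxy-epi-quinidin-9-yl or 9-deoxy-epi-quinin-9-yl)thiourea (20 mol %, the pseudo-enantiomer that gives the 2S,2''S product), toluene, 4 Å MS, 0 °C to rt, dark; chromatography
Reagents that add atoms: none
Why: Proposed new method: the quinuclidine nitrogen takes up the 2'-OH proton while the two thiourea N–H bonds bind the C4 carbonyl, so the phenolate adds 6-endo-trig to one face of the benzylidene carbon inside the chiral pocket and sets C2 and then C2'' as S; the enol is protonated at C3, and the amine equilibrates C3 and C3'' to the more stable 2,3-trans (diequatorial) arrangement, which with 2S,2''S can only be 3R,3''R, while the two successive closures under one catalyst channel most stereo-errors into a separable meso-type diastereomer. The closest known reaction type is the cinchona-thiourea-catalysed intramolecular oxa-Michael cyclisation of 2'-hydroxychalcones bearing an α-ester (alkylidene β-keto esters); a singly activated, α-alkenyl enone and a two-fold closure that keeps C3 as a stereocentre have not been shown.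

Step 10
Reactants: 18 tetrabenzyl biflavanone
Product: 19 (2S,3R,2''S,3''R)-5,7,5'',7''-tetrahydroxy-4',4'''-dimethoxy-3,3''-biflavanone
Conditions: H2 (1 atm), 10% Pd/C, EtOAc–MeOH, rt
Reagents that add atoms: none
Why: Catalytic hydrogenolysis of the four benzyl aryl ethers runs under neutral conditions, under which the flavanone C2–O1 bonds, the ketones and the base-sensitive centres C2 and C3 should be left alone if the reaction is stopped at full debenzylation.

Step 11
Reactants: 19 tetraol
Product: 20 ruixianglangdusu B, (2S,3R,2''S,3''R)-5,7,5''-trihydroxy-7'',4',4'''-trimethoxy-3,3''-biflavanone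
Conditions: MeOH (1.0 equiv), PPh3 (1.0 equiv), DIAD (1.0 equiv), THF, 0 °C; recovered 19 recycled
Reagents that add atoms: methanol, CO
Why: Mitsunobu etherification needs no added base, so C2 and C3 are not endangered; the 7-hydroxyls (vinylogous acids para to the carbonyl) react far ahead of the chelated 5-hydroxyls, both 7-hydroxyls of twofold-symmetric 19 lead to the same compound, and one equivalent of reagent limits double methylation.

## Compound list

1 | dimethyl succinate | COC(=O)CCC(=O)OC | starting material
2 | 4-methoxybenzaldehyde | COc1ccc(C=O)cc1 | starting material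
3 | (E)-3-(methoxycarbonyl)-4-(4-methoxyphenyl)but-3-enoic acid | COC(=O)/C(CC(=O)O)=C/c1ccc(OC)cc1 | intermediate
4 | dimethyl (E)-2-(4-methoxybenzylidene)succinate | COC(=O)/C(CC(=O)OC)=C/c1ccc(OC)cc1 | intermediate
5 | (2E,3E)-3-(methoxycarbonyl)-2-(4-methoxybenzylidene)-4-(4-methoxyphenyl)but-3-enoic acid | COc1ccc(/C=C(/C(=O)OC)C(=C/c2ccc(OC)cc2)\C(=O)O)cc1 | intermediate
6 | (2E,3E)-2,3-bis(4-methoxybenzylidene)succinic acid | COc1ccc(/C=C(/C(=O)O)C(=C/c2ccc(OC)cc2)\C(=O)O)cc1 | intermediate
7 | phloroglucinol | Oc1cc(O)cc(O)c1 | starting material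
8 | 3,5-bis(benzyloxy)phenol | Oc1cc(OCc2ccccc2)cc(OCc2ccccc2)c1 | intermediate
9 | 3,5-bis(benzyloxy)-2-bromophenol | Oc1cc(OCc2ccccc2)cc(OCc2ccccc2)c1Br | intermediate
10 | [3,5-bis(benzyloxy)-2-bromophenoxy]trimethylsilane | C[Si](C)(C)Oc1cc(OCc2ccccc2)cc(OCc2ccccc2)c1Br | intermediate
11 | lithium 3,5-bis(benzyloxy)-2-(trimethylsilyl)phenolate | [Li+].[O-]c1cc(OCc2ccccc2)cc(OCc2ccccc2)c1[Si](C)(C)C | intermediate
12 | 3,5-bis(benzyloxy)-2-(trimethylsilyl)phenyl trifluoromethanesulfonate | C[Si](C)(C)c1c(OS(=O)(=O)C(F)(F)F)cc(OCc2ccccc2)cc1OCc1ccccc1 | intermediate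
13 | 3,5-bis(benzyloxy)benzyne (1,2-didehydro-3,5-bis(benzyloxy)benzene) | C1#CC(OCc2ccccc2)=CC(OCc2ccccc2)=C1 | intermediate
14 | (2E,3E)-3-[2,4-bis(benzyloxy)-6-hydroxybenzoyl]-2-(4-methoxybenzylidene)-4-(4-methoxyphenyl)but-3-enoic acid | COc1ccc(/C=C(/C(=O)c2c(O)cc(OCc3ccccc3)cc2OCc2ccccc2)C(=C/c2ccc(OC)cc2)\C(=O)O)cc1 | intermediate
15 | dipotassium bis-phenolate of 16 | COc1ccc(/C=C(/C(=O)c2c([O-])cc(OCc3ccccc3)cc2OCc2ccccc2)C(=C/c2ccc(OC)cc2)\C(=O)c2c([O-])cc(OCc3ccccc3)cc2OCc2ccccc2)cc1.[K+].[K+] | intermediate
16 | (2E,3E)-1,4-bis[2,4-bis(benzyloxy)-6-hydroxyphenyl]-2,3-bis(4-methoxybenzylidene)butane-1,4-dione | COc1ccc(/C=C(/C(=O)c2c(O)cc(OCc3ccccc3)cc2OCc2ccccc2)C(=C/c2ccc(OC)cc2)\C(=O)c2c(O)cc(OCc3ccccc3)cc2OCc2ccccc2)cc1 | intermediate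
17 | (2S,3R)-5,7-bis(benzyloxy)-3-[(E)-3-[2,4-bis(benzyloxy)-6-hydroxyphenyl]-1-(4-methoxyphenyl)-3-oxoprop-1-en-2-yl]-2-(4-methoxyphenyl)chroman-4-one | COc1ccc([C@H]2Oc3cc(OCc4ccccc4)cc(OCc4ccccc4)c3C(=O)[C@@H]2C(=C/c2ccc(OC)cc2)\C(=O)c2c(O)cc(OCc3ccccc3)cc2OCc2ccccc2)cc1 | intermediate
18 | (2S,3R,2''S,3''R)-5,7,5'',7''-tetrakis(benzyloxy)-4',4'''-dimethoxy-3,3''-biflavanone | COc1ccc([C@H]2Oc3cc(OCc4ccccc4)cc(OCc4ccccc4)c3C(=O)[C@@H]2[C@H]2C(=O)c3c(OCc4ccccc4)cc(OCc4ccccc4)cc3O[C@@H]2c2ccc(OC)cc2)cc1 | intermediate
19 | (2S,3R,2''S,3''R)-5,7,5'',7''-tetrahydroxy-4',4'''-dimethoxy-3,3''-biflavanone | COc1ccc([C@H]2Oc3cc(O)cc(O)c3C(=O)[C@@H]2[C@H]2C(=O)c3c(O)cc(O)cc3O[C@@H]2c2ccc(OC)cc2)cc1 | intermediate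
20 | ruixianglangdusu B | COc1ccc([C@H]2Oc3cc(O)cc(O)c3C(=O)[C@@H]2[C@H]2C(=O)c3c(O)cc(OC)cc3O[C@@H]2c2ccc(OC)cc2)cc1 | target

Total step count: 11
Longest linear sequence: 8 steps (7 → 8 → 9 → 10 → 12 → 16 → 18 → 19 → 20)

## Steps most likely to fail

**Step 9.**
- Closure of a singly activated, α-branched enone may be sluggish.
- The second closure may suffer poor facial selectivity if the first-formed centres oppose the catalyst.
- Retro-oxa-Michael reaction may erode the selectivity.
- In the half-closed stage the remaining benzylidene double bond may shift by prototropy.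

The fallback sets out from 16 and uses the classical non-selective chalcone–flavanone isomerisation (NaOAc, EtOH, reflux), followed by equilibration with a little Et3N to the all-trans series. This should give 18 together with its mirror-image biflavanone F1 and the meso-type (2S,3R,2''R,3''S) biflavanone F2. F2 is removed on silica. The racemate is split by preparative HPLC on a polysaccharide carbamate chiral phase, and the route is rejoined at 18. F1 and F2 are returned to 16 by the KOH opening and cold acidification used in step 8.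

**Step 8.**
- The aryl anion may be protonated before the acyl shift, giving O-arylation only.
- The liberated phenol may be arylated further by surplus aryne.
- The second insertion may stall for steric reasons.
- The second aryl anion may attack the first ketone.

The fallback makes the same ortho-metalated aryl ester without an aryne and sets out from 6 and 9. Acetyl chloride at reflux closes 6 to the cyclic anhydride (3E,4E)-3,4-bis(4-methoxybenzylidene)oxolane-2,5-dione F3. The phenolate of 9 (NaH, THF) opens F3 to the mono(2-bromoaryl) ester acid F4. Steglich esterification (EDC, DMAP, CH2Cl2) with a second portion of 9 gives the bis(2-bromoaryl) ester F5. n-BuLi (2.2 equiv, THF, −100 °C) then triggers bromine–lithium exchange and the anionic ortho-Fries acyl shift on both esters. A cold acid quench rejoins the route at 16.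

**Step 11.**
- Over-methylation would consume material irreversibly.
- Separation of products that differ by one methyl group may be hard.

The fallback sets out from 19 and makes the statistical event reversible. TBDPSCl (1.0 equiv), imidazole and DMF at 0 °C should give the 7-O-TBDPS mono-ether F6 beside the 7,7''-bis-O-TBDPS ether F7. These differ strongly in polarity, and F7 is taken back to 19 with HF·pyridine. F6 is methylated to completion at the only free 7''-hydroxyl under Mitsunobu conditions (excess MeOH, PPh3, DIAD), giving the 7-O-TBDPS 7''-O-methyl ether F8. HF·pyridine in THF then removes the silyl group and the route ends at 20.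

## Further compounds

F1 | step 9 | (2R,3S,2''R,3''S)-5,7,5'',7''-tetrakis(benzyloxy)-4',4'''-dimethoxy-3,3''-biflavanone | COc1ccc([C@@H]2Oc3cc(OCc4ccccc4)cc(OCc4ccccc4)c3C(=O)[C@H]2[C@@H]2C(=O)c3c(OCc4ccccc4)cc(OCc4ccccc4)cc3O[C@H]2c2ccc(OC)cc2)cc1
F2 | step 9 | (2S,3R,2''R,3''S)-5,7,5'',7''-tetrakis(benzyloxy)-4',4'''-dimethoxy-3,3''-biflavanone | COc1ccc([C@H]2Oc3cc(OCc4ccccc4)cc(OCc4ccccc4)c3C(=O)[C@@H]2[C@@H]2C(=O)c3c(OCc4ccccc4)cc(OCc4ccccc4)cc3O[C@H]2c2ccc(OC)cc2)cc1
F3 | step 8 | (3E,4E)-3,4-bis(4-methoxybenzylidene)oxolane-2,5-dione | COc1ccc(/C=C2/C(=O)OC(=O)/C2=C/c2ccc(OC)cc2)cc1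
F4 | step 8 | (2E,3E)-3-{[3,5-bis(benzyloxy)-2-bromophenoxy]carbonyl}-2-(4-methoxybenzylidene)-4-(4-methoxyphenyl)but-3-enoic acid | COc1ccc(/C=C(/C(=O)Oc2cc(OCc3ccccc3)cc(OCc3ccccc3)c2Br)C(=C/c2ccc(OC)cc2)\C(=O)O)cc1
F5 | step 8 | bis[3,5-bis(benzyloxy)-2-bromophenyl] (2E,3E)-2,3-bis(4-methoxybenzylidene)succinate | COc1ccc(/C=C(/C(=O)Oc2cc(OCc3ccccc3)cc(OCc3ccccc3)c2Br)C(=C/c2ccc(OC)cc2)\C(=O)Oc2cc(OCc3ccccc3)cc(OCc3ccccc3)c2Br)cc1
F6 | step 11 | (2S,3R,2''S,3''R)-7-(tert-butyldiphenylsilyloxy)-5,5'',7''-trihydroxy-4',4'''-dimethoxy-3,3''-biflavanone | COc1ccc([C@H]2Oc3cc(O[Si](c4ccccc4)(c4ccccc4)C(C)(C)C)cc(O)c3C(=O)[C@@H]2[C@H]2C(=O)c3c(O)cc(O)cc3O[C@@H]2c2ccc(OC)cc2)cc1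
F7 | step 11 | (2S,3R,2''S,3''R)-7,7''-bis(tert-butyldiphenylsilyloxy)-5,5''-dihydroxy-4',4'''-dimethoxy-3,3''-biflavanone | COc1ccc([C@H]2Oc3cc(O[Si](c4ccccc4)(c4ccccc4)C(C)(C)C)cc(O)c3C(=O)[C@@H]2[C@H]2C(=O)c3c(O)cc(O[Si](c4ccccc4)(c4ccccc4)C(C)(C)C)cc3O[C@@H]2c2ccc(OC)cc2)cc1
F8 | step 11 | (2S,3R,2''S,3''R)-7-(tert-butyldiphenylsilyloxy)-5,5''-dihydroxy-7'',4',4'''-trimethoxy-3,3''-biflavanone | COc1ccc([C@H]2Oc3cc(O[Si](c4ccccc4)(c4ccccc4)C(C)(C)C)cc(O)c3C(=O)[C@@H]2[C@H]2C(=O)c3c(O)cc(OC)cc3O[C@@H]2c2ccc(OC)cc2)cc1
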